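The upper pyran ring (O1, C2, C3, C4, C4a, C8a) is disconnected at its aryl ether bond O1–C8a and traced back to the cyclopentanone ring of a 3-aryl-indan-1-one. On this carbocycle the C4 diarylmethine stereocentre is set by asymmetric reductive Heck cyclization of a chalcone built from C8-formylated, perbenzylated (−)-epiafzelechin. Baeyer–Villiger oxygen insertion between the carbonyl carbon (future C2) and the arene carbon (future C8a) then enlarges the five-membered ketone to the six-membered lactone in one operation, leaving C4 untouched. Enol phosphate formation, Suzuki arylation at C2 and hydrogenation anti to the C4 aryl group complete the 2,4-cis flavan.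

Key step: step 7

Assumption: (−)-epiafzelechin, the 2R,3R flavan-3-ol that forms the lower unit, is taken as a purchasable single enantiomer; its two stereocentres are carried through unchanged.
Abbreviation: Ar′ = (2R,3R)-3,5,7-tris(benzyloxy)-2-[4-(benzyloxy)phenyl]chroman-8-yl, the perbenzylated epiafzelechin unit bonded through C8.

Step 1
Reactants: 1 (−)-epiafzelechin; 2 benzyl bromide
Product: 4 (2R,3R)-3,5,7-tris(benzyloxy)-2-[4-(benzyloxy)phenyl]chromane (Ar′–H), via tri-O-benzyl ether 3 (not isolated)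
Conditions: BnBr, K2CO3, DMF, rt; then NaH, 0 °C → rt (one pot)
Reagents that add atoms: benzyl bromide (2), BrCc1ccccc1
Why: Williamson etherification, phenols first under carbonate and the C3 alkoxide afterwards with NaH, so that the strong base meets the flavan only after the 4′-phenol is capped and C2/C3 should stay 2R,3R.

Step 2
Reactants: 4 Ar′–H; 5 N-bromosuccinimide
Product: 6 (2R,3R)-3,5,7-tris(benzyloxy)-2-[4-(benzyloxy)phenyl]-8-bromochromane (Ar′–Br)
Conditions: NBS (1.0 equiv), CH2Cl2, −78 → 0 °C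
Reagents that add atoms: N-bromosuccinimide (5), O=C1CCC(=O)N1Br
Why: Electrophilic aromatic bromination of the phloroglucinol-type A ring, which in 5,7-di-O-benzyl flavan-3-ol ethers is known to go to C8 and not to C6.

Step 3
Reactants: 6 Ar′–Br; 7 N,N-dimethylformamide
Product: 9 (2R,3R)-3,5,7-tris(benzyloxy)-2-[4-(benzyloxy)phenyl]chromane-8-carbaldehyde (Ar′–CHO), via aryllithium Ar′–Li 8 (not isolated)
Conditions: t-BuLi (2.1 equiv), THF, −78 °C; DMF, −78 °C → rt; H2O
Reagents that add atoms: N,N-dimethylformamide (7), CN(C)C=O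
Why: Bromine–lithium exchange followed by formylation of the aryllithium with DMF (Bouveault aldehyde synthesis), with the ether stereocentres inert at −78 °C.

Step 4
Reactants: 10 1-(2-bromo-5-hydroxyphenyl)ethan-1-one; 2 benzyl bromide
Product: 11 1-[5-(benzyloxy)-2-bromophenyl]ethan-1-one
Conditions: BnBr, K2CO3, DMF, 60 °C
Reagents that add atoms: benzyl bromide (2), BrCc1ccccc1
Why: Williamson etherification of the phenol, giving a protecting group that leaves with the others in the last step.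

Step 5
Reactants: 9 Ar′–CHO; 11 1-[5-(benzyloxy)-2-bromophenyl]ethan-1-one
Product: 13 (E)-1-[5-(benzyloxy)-2-bromophenyl]-3-Ar′-prop-2-en-1-one, via aldol adduct 12 (not isolated)
Conditions: KOH, EtOH–THF, rt → 40 °C
Reagents that add atoms: none
Why: Claisen–Schmidt condensation, in which the non-enolizable aldehyde cannot self-condense and E1cB dehydration of the aldol should give the E-enone.

Step 6
Reactants: 13 (E)-1-[5-(benzyloxy)-2-bromophenyl]-3-Ar′-prop-2-en-1-one
Product: 14 (3S)-6-(benzyloxy)-3-Ar′-2,3-dihydro-1H-inden-1-one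
Conditions: Pd(OAc)2 (5 mol %), Xyl-MeO-BIPHEP (6 mol %; antipode that gives 3S), HCO2Na, DMF, 80 °C
Reagents that add atoms: none
Why: Intramolecular asymmetric reductive Heck reaction (oxidative addition into C–Br, aryl transfer to the enone β-carbon, formate reduction of the Pd enolate), in which the chiral bisphosphine on Pd selects the enone face and so sets C3 (future C4) under catalyst control, the remote flavan stereocentres being expected to have little influence.

Step 7
Reactants: 14 (3S)-6-(benzyloxy)-3-Ar′-2,3-dihydro-1H-inden-1-one; 15 meta-chloroperoxybenzoic acid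
Product: 17 (4S)-7-(benzyloxy)-4-Ar′-chroman-2-one, via Criegee adduct 16 (not isolated)
Conditions: mCPBA (1.5 equiv), TsOH·H2O (cat.), 4 Å MS, CH2Cl2, 4 °C, dark
Reagents that add atoms: meta-chloroperoxybenzoic acid (15), OOC(=O)c1cccc(Cl)c1
Why: Acid-catalysed addition of the peracid to the C1 carbonyl gives the Criegee adduct 16, in which the aromatic carbon C7a, antiperiplanar to the O–O bond, shifts from C1 to the proximal peroxide oxygen as m-chlorobenzoate leaves, so that oxygen is inserted between the carbonyl carbon (future C2) and the arene carbon (future C8a). The closest known reaction type is the Baeyer–Villiger ring enlargement of 1-indanones, 3-aryl-1-indanones included, to 3,4-dihydrocoumarins. No ring is closed by cyclization: the six-membered lactone (O1, C2, C3, C4, C4a, C8a) arises by a one-atom enlargement of the five-membered ketone through a 1,2-shift from carbon to oxygen. No stereocentre is formed; the migrating atom is sp2, and C3 of the indanone, which takes no part, becomes C4 with its S configuration intact. The step needs regioselectivity (aryl over C2 methylene migration), which the higher migratory aptitude of the aryl group in 1-indanones should secure, and chemoselectivity for the ketone over the benzyloxy arenes, for which the acid catalysis of carbonyl addition, the low temperature, the limited excess of oxidant and the flanking of the only free position of the Ar′ arene (C6) by two benzyloxy groups are relied on.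

Step 8
Reactants: 17 (4S)-7-(benzyloxy)-4-Ar′-chroman-2-one; 18 diphenyl chlorophosphate
Product: 20 (4S)-7-(benzyloxy)-4-Ar′-4H-chromen-2-yl diphenyl phosphate, via potassium enolate 19 (not isolated)
Conditions: (PhO)2P(O)Cl, KHMDS, THF–DMPU, −78 °C
Reagents that add atoms: diphenyl chlorophosphate (18), O=P(Cl)(Oc1ccccc1)Oc1ccccc1
Why: O-Phosphorylation of the lactone enolate (ketene acetal phosphate formation) with the electrophile present from the start, so that trapping at −78 °C should outrun ketene formation, while C4 is not acidic and keeps its configuration.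

Step 9
Reactants: 20 (4S)-7-(benzyloxy)-4-Ar′-4H-chromen-2-yl diphenyl phosphate; 21 4-(benzyloxy)phenylboronic acid
Product: 22 (4S)-7-(benzyloxy)-2-[4-(benzyloxy)phenyl]-4-Ar′-4H-chromene
Conditions: Pd(PPh3)4 (5 mol %), 2 M aq Na2CO3, DME, 80 °C
Reagents that add atoms: 4-(benzyloxy)phenylboronic acid (21), OB(O)c1ccc(OCc2ccccc2)cc1
Why: Suzuki–Miyaura coupling at the C(sp2)–O bond of the ketene acetal phosphate, run under basic conditions that the acid-labile 2-aryl-4H-chromene should tolerate.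

Step 10
Reactants: 22 (4S)-7-(benzyloxy)-2-[4-(benzyloxy)phenyl]-4-Ar′-4H-chromene
Product: 23 target CNP0254623.1 = (2R,3R)-8-[(2S,4S)-7-hydroxy-2-(4-hydroxyphenyl)chroman-4-yl]-2-(4-hydroxyphenyl)chromane-3,5,7-triol
Conditions: H2 (3 bar), Pd(OH)2/C, THF–MeOH, rt
Reagents that add atoms: none
Why: Catalytic hydrogenation with concurrent hydrogenolysis of the five benzyl ethers, in which H2 should add to the C2=C3 enol ether from the face opposite the pseudoaxial C4 aryl group, placing H-2 trans to that group and the C2 aryl cis to it (2S from 4S), a sense that should persist even if palladium walks the double bond, because C2 is then formed first and directs the return of hydrogen to C4.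

Compound list
1 | (−)-epiafzelechin, (2R,3R)-2-(4-hydroxyphenyl)chromane-3,5,7-triol | Oc1cc(O)c2c(c1)O[C@H](c1ccc(O)cc1)[C@H](O)C2 | starting material
2 | benzyl bromide | BrCc1ccccc1 | starting material
3 | (2R,3R)-5,7-bis(benzyloxy)-2-[4-(benzyloxy)phenyl]chroman-3-ol | C(c1ccccc1)Oc1cc(OCc2ccccc2)c2c(c1)O[C@H](c1ccc(OCc3ccccc3)cc1)[C@H](O)C2 | intermediate
4 | (2R,3R)-3,5,7-tris(benzyloxy)-2-[4-(benzyloxy)phenyl]chromane (Ar′–H) | C(c1ccccc1)Oc1cc(OCc2ccccc2)c2c(c1)O[C@H](c1ccc(OCc3ccccc3)cc1)[C@H](OCc1ccccc1)C2 | intermediate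
5 | N-bromosuccinimide | O=C1CCC(=O)N1Br | starting material
6 | (2R,3R)-3,5,7-tris(benzyloxy)-2-[4-(benzyloxy)phenyl]-8-bromochromane (Ar′–Br) | C(c1ccccc1)Oc1cc(OCc2ccccc2)c2c(c1Br)O[C@H](c1ccc(OCc3ccccc3)cc1)[C@H](OCc1ccccc1)C2 | intermediate
7 | N,N-dimethylformamide | CN(C)C=O | starting material
8 | 8-lithio derivative Ar′–Li | C(c1ccccc1)Oc1cc(OCc2ccccc2)c2c(c1[Li])O[C@H](c1ccc(OCc3ccccc3)cc1)[C@H](OCc1ccccc1)C2 | intermediate
9 | (2R,3R)-3,5,7-tris(benzyloxy)-2-[4-(benzyloxy)phenyl]chromane-8-carbaldehyde (Ar′–CHO) | C(c1ccccc1)Oc1cc(OCc2ccccc2)c2c(c1C=O)O[C@H](c1ccc(OCc3ccccc3)cc1)[C@H](OCc1ccccc1)C2 | intermediate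
10 | 1-(2-bromo-5-hydroxyphenyl)ethan-1-one | CC(=O)c1cc(O)ccc1Br | starting material
11 | 1-[5-(benzyloxy)-2-bromophenyl]ethan-1-one | CC(=O)c1cc(OCc2ccccc2)ccc1Br | intermediate
12 | 1-[5-(benzyloxy)-2-bromophenyl]-3-hydroxy-3-Ar′-propan-1-one (carbinol epimers) | OC(CC(=O)c1cc(OCc2ccccc2)ccc1Br)c3c(OCc4ccccc4)cc(OCc4ccccc4)c4c3O[C@H](c3ccc(OCc5ccccc5)cc3)[C@H](OCc3ccccc3)C4 | intermediate
13 | (E)-1-[5-(benzyloxy)-2-bromophenyl]-3-Ar′-prop-2-en-1-one | O=C(/C=C/c3c(OCc4ccccc4)cc(OCc4ccccc4)c4c3O[C@H](c3ccc(OCc5ccccc5)cc3)[C@H](OCc3ccccc3)C4)c1cc(OCc2ccccc2)ccc1Br | intermediate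
14 | (3S)-6-(benzyloxy)-3-Ar′-2,3-dihydro-1H-inden-1-one | O=C1C[C@H](c3c(OCc4ccccc4)cc(OCc4ccccc4)c4c3O[C@H](c3ccc(OCc5ccccc5)cc3)[C@H](OCc3ccccc3)C4)c2ccc(OCc3ccccc3)cc21 | intermediate
15 | meta-chloroperoxybenzoic acid | OOC(=O)c1cccc(Cl)c1 | starting material
16 | (3S)-6-(benzyloxy)-1-hydroxy-3-Ar′-indan-1-yl 3-chloroperoxybenzoate (Criegee adduct, C1 epimers) | OC1(OOC(=O)c6cccc(Cl)c6)C[C@H](c3c(OCc4ccccc4)cc(OCc4ccccc4)c4c3O[C@H](c3ccc(OCc5ccccc5)cc3)[C@H](OCc3ccccc3)C4)c2ccc(OCc3ccccc3)cc21 | intermediate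
17 | (4S)-7-(benzyloxy)-4-Ar′-chroman-2-one | O=C1C[C@H](c3c(OCc4ccccc4)cc(OCc4ccccc4)c4c3O[C@H](c3ccc(OCc5ccccc5)cc3)[C@H](OCc3ccccc3)C4)c2ccc(OCc3ccccc3)cc2O1 | intermediate
18 | diphenyl chlorophosphate | O=P(Cl)(Oc1ccccc1)Oc1ccccc1 | starting material
19 | potassium (4S)-7-(benzyloxy)-4-Ar′-4H-chromen-2-olate | [K+].[O-]C1=C[C@H](c3c(OCc4ccccc4)cc(OCc4ccccc4)c4c3O[C@H](c3ccc(OCc5ccccc5)cc3)[C@H](OCc3ccccc3)C4)c2ccc(OCc3ccccc3)cc2O1 | intermediate
20 | (4S)-7-(benzyloxy)-4-Ar′-4H-chromen-2-yl diphenyl phosphate | O=P(Oc1ccccc1)(Oc1ccccc1)OC1=C[C@H](c3c(OCc4ccccc4)cc(OCc4ccccc4)c4c3O[C@H](c3ccc(OCc5ccccc5)cc3)[C@H](OCc3ccccc3)C4)c2ccc(OCc3ccccc3)cc2O1 | intermediate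
21 | 4-(benzyloxy)phenylboronic acid | OB(O)c1ccc(OCc2ccccc2)cc1 | starting material
22 | (4S)-7-(benzyloxy)-2-[4-(benzyloxy)phenyl]-4-Ar′-4H-chromene | C(c1ccccc1)Oc1ccc(cc1)C1=C[C@H](c3c(OCc4ccccc4)cc(OCc4ccccc4)c4c3O[C@H](c3ccc(OCc5ccccc5)cc3)[C@H](OCc3ccccc3)C4)c2ccc(OCc3ccccc3)cc2O1 | intermediate
23 | CNP0254623.1, (2R,3R)-8-[(2S,4S)-7-hydroxy-2-(4-hydroxyphenyl)chroman-4-yl]-2-(4-hydroxyphenyl)chromane-3,5,7-triol | Oc1ccc([C@@H]2C[C@H](c3c(O)cc(O)c4c3O[C@H](c3ccc(O)cc3)[C@H](O)C4)c3ccc(O)cc3O2)cc1 | target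

Total step count: 10. Longest linear sequence: 9 (steps 1–3 and 5–10).

Steps most likely to fail

Step 6. Aryl transfer to the β-carbon, which carries a doubly ortho-substituted arene, may be slow, so that hydrodebromination of the aryl–palladium species or plain conjugate reduction of the enone takes over, and facial discrimination may be low. The fallback sets out from 13 and comes back at 14. Cyclization of 13 under ordinary Heck conditions (Pd(OAc)2, PPh3, Et3N, DMF, 100 °C) should give 6-(benzyloxy)-3-Ar′-1H-inden-1-one F1. Corey–Bakshi–Shibata reduction of its carbonyl (Me-CBS antipode that gives 1R, BH3·SMe2, THF, −20 °C) should give (1R)-6-(benzyloxy)-3-Ar′-1H-inden-1-ol F2. DABCO in THF at 60 °C should then bring about a suprafacial 1,3-hydrogen shift and tautomerization that carry the C1 configuration over to C3 and deliver 14. The stereocentre is thus set by hydride delivery to a carbonyl and not by arylpalladation.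

Step 7. The peracid may hydroxylate the trialkoxy arene of Ar′ electrophilically, or the C2 methylene may migrate in place of the aryl carbon. The fallback sets out from 14 and comes back at 17, and keeps the ring enlargement but changes its mechanism to a Hock rearrangement. NaBH4 (MeOH–THF, 0 °C) should give (3S)-6-(benzyloxy)-3-Ar′-indan-1-ol F3 as C1 epimers, both usable. Hydrogen peroxide (50 %, cat. H2SO4, Et2O, 0 °C) should convert it through the benzylic cation into (3S)-6-(benzyloxy)-3-Ar′-indan-1-yl hydroperoxide F4. BF3·OEt2 (CH2Cl2, −20 °C) should then trigger migration of the aryl carbon from C1 to oxygen; the ring-enlarged oxocarbenium ion takes up water to give (4S)-7-(benzyloxy)-4-Ar′-chroman-2-ol F5, which TPAP/NMO should oxidize to 17. Here hydrogen peroxide acts as a nucleophile on a cation, and no peracid meets the electron-rich arene.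

Step 8. The aryl ester enolate may fragment to a ketene and a phenoxide faster than it is phosphorylated, and the ketene acetal phosphate may hydrolyse on isolation. The fallback sets out from 17 and comes back at 22. One equivalent of 4-(benzyloxy)phenyllithium F6 (from 1-(benzyloxy)-4-bromobenzene and n-BuLi, THF, −78 °C, inverse addition) should add to the lactone carbonyl; collapse of the adduct gives (3S)-3-[4-(benzyloxy)-2-hydroxyphenyl]-1-[4-(benzyloxy)phenyl]-3-Ar′-propan-1-one F7. PPTS in toluene over 4 Å molecular sieves at 80 °C should close the hemiketal and dehydrate it to 22, with C4 unaffected.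

Further compounds
F1 | step 6 | 6-(benzyloxy)-3-Ar′-1H-inden-1-one | O=C1C=C(c3c(OCc4ccccc4)cc(OCc4ccccc4)c4c3O[C@H](c3ccc(OCc5ccccc5)cc3)[C@H](OCc3ccccc3)C4)c2ccc(OCc3ccccc3)cc21
F2 | step 6 | (1R)-6-(benzyloxy)-3-Ar′-1H-inden-1-ol | O[C@@H]1C=C(c3c(OCc4ccccc4)cc(OCc4ccccc4)c4c3O[C@H](c3ccc(OCc5ccccc5)cc3)[C@H](OCc3ccccc3)C4)c2ccc(OCc3ccccc3)cc21
F3 | step 7 | (3S)-6-(benzyloxy)-3-Ar′-indan-1-ol (C1 epimers) | OC1C[C@H](c3c(OCc4ccccc4)cc(OCc4ccccc4)c4c3O[C@H](c3ccc(OCc5ccccc5)cc3)[C@H](OCc3ccccc3)C4)c2ccc(OCc3ccccc3)cc21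
F4 | step 7 | (3S)-6-(benzyloxy)-3-Ar′-indan-1-yl hydroperoxide (C1 epimers) | OOC1C[C@H](c3c(OCc4ccccc4)cc(OCc4ccccc4)c4c3O[C@H](c3ccc(OCc5ccccc5)cc3)[C@H](OCc3ccccc3)C4)c2ccc(OCc3ccccc3)cc21
F5 | step 7 | (4S)-7-(benzyloxy)-4-Ar′-chroman-2-ol (C2 epimers) | OC1C[C@H](c3c(OCc4ccccc4)cc(OCc4ccccc4)c4c3O[C@H](c3ccc(OCc5ccccc5)cc3)[C@H](OCc3ccccc3)C4)c2ccc(OCc3ccccc3)cc2O1
F6 | step 8 | 4-(benzyloxy)phenyllithium | [Li]c1ccc(OCc2ccccc2)cc1
F7 | step 8 | (3S)-3-[4-(benzyloxy)-2-hydroxyphenyl]-1-[4-(benzyloxy)phenyl]-3-Ar′-propan-1-one | O=C(C[C@H](c3c(OCc4ccccc4)cc(OCc4ccccc4)c4c3O[C@H](c3ccc(OCc5ccccc5)cc3)[C@H](OCc3ccccc3)C4)c1ccc(OCc2ccccc2)cc1O)c1ccc(OCc2ccccc2)cc1
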